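Every left-handed substrate consumed costs one partner, so the easy sum is a subtraction. In the cedar run, c(left-handed substrate) stood at 11.5 mM after 80.0 min, a loss of 8.52 mM against 17.6 mM of partner charged, about half. The next run must be chosen with that shortfall in view.

common to all: left-handed substrate 20 mM; right-handed substrate 20 mM
- cedar: partner 0.88 equiv; run made earlier
- alder: partner 4.4 equiv; run made earlier
- winter: partner 3.00 equiv; time 2.0 h
- summer: partner 0.750 equiv; time 2.0 h

| run | time / min | right-handed substrate / % | left-handed substrate / % |
|---|---|---|---|
| cedar | 8.00 | 50.5 | 36.0 |
| cedar | 20.0 | 49.7 | 33.4 |
| cedar | 40.0 | 49.9 | 31.9 |
| cedar | 60.0 | 48.5 | 29.8 |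
| cedar | 80.0 | 49.7 | 28.7 |
| alder | 8.00 | 48.9 | 9.4 |
| alder | 20.0 | 48.1 | 4.6 |
| alder | 40.0 | 46.8 | 1.8 |
| alder | 60.0 | 46.0 | 1.7 |
| alder | 80.0 | 46.3 | 0.4 |

(each reading ± 0.5 percentage points)

- partner is single-handed; left-handed substrate and right-handed substrate are mirror images of each other, charged as a racemate, each of them at the stated concentration
- steps that have been proposed: partner + left-handed substrate -> left-handed product; partner + right-handed substrate -> right-handed product; partner <-> dormant form; partner -> decomposed reagent; partner -> decomposition product
- an excess is the difference of the two amounts in percent of their sum
- an excess is below zero if the other one leads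
- the handed part of partner does not stay in what it makes, so the products of the two hands are mirror images too

- which one finishes higher in excess of right-handed substrate over left-handed substrate among what is left of the two ("neither" within 2 percentage points) (winter / summer / neither)
- excess of right-handed substrate over left-handed substrate among what is left of the two at the end, winter
- excess of right-handed substrate over left-handed substrate among what is left of the two at the end, summer

My reckoning gives partner two fates: reaction with left-handed substrate, at a rate proportional to c(left-handed substrate), and first-order loss, at a rate independent of it. Summing the shares down a run gives: partner spent = (start − c) + c× ln(start/c), with the dormant form counted as a delay. Taking cedar's charge as spent gives 16.4 mM for c×, the crossover concentration: the c(left-handed substrate) at which the two fates take equal shares of partner.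

The summer flask charges 15.0 mM of partner, less than the 20 mM of left-handed substrate, so partner is the limiting reagent there. Cedar's share leaves 12.7 mM, for which the rule asks 14.7 mM of partner. With right-handed substrate at cedar's reading of 49.7%, the reckoning puts the excess in summer at 21.9%.

The winter flask charges 60.0 mM. Counting the whole charge of left-handed substrate as consumed, the rule leaves 1.73 mM, below the crossover. With right-handed substrate at alder's reading of 46.3%, the reckoning puts the excess in winter at 82.9%, so I would run winter.

The forecast also names winter, with 92% for winter and 24% for summer, reading “a fast burst that stalls by about 8 min”. Both its numbers lie above mine.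

    partner + left-handed substrate → left-handed product (k = 0.0740 L mol⁻¹ s⁻¹)
    partner + right-handed substrate → right-handed product (k = 0.00140 L mol⁻¹ s⁻¹)
    partner ⇌ dormant form (K = 2.40, k = 0.00120 s⁻¹)
    partner → decomposed reagent (k = 9.00 × 10⁻⁴ s⁻¹)
    partner → decomposition product (k = 4.00 × 10⁻⁶ s⁻¹)

The flasks give winter as the higher, with 87.6% for winter and 24.1% for summer. The neighbouring flask is like winter but with 1.80 equiv of partner, a charge of 36.0 mM. It ends at 2.00 h with c(left-handed substrate) at 4.81 mM, below the crossover. For that amount, the rule with cedar's c× asks 38.5 mM of partner spent, 2.50 mM over the charge. The excess of right-handed substrate in that neighbouring flask stands at 60.4%.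

The earlier runs and the new flask are simulated with made-up constants.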